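The readings stem from a simulated flask with constants of no real substance; scatter was added.

Points per hour of the J charged was the unit I reckoned in when you asked for a quick number.

| setting | theta | beta | flask |
|---|---|---|---|
| J | 0.29 M | 0.29 M | 0.29 M |
| Q | 2 equiv | 8 equiv | 4.00 equiv |
| Z | 0.29 M | 0.29 M | 0.290 M |
| remark | run made earlier | run made earlier |  |
| time |  |  | 1.0 h |
| volume of the second phase over the first |  |  | 2.0 |

| run | time / min | D / % | L / % |
|---|---|---|---|
| theta | 8.00 | 78 | 77 |
| theta | 15.0 | 96 | 89 |
| theta | 20.0 | 97 | 92 |
| theta | 30.0 | 94 | 93 |
| theta | 40.0 | 96 | 96 |
| beta | 3.00 | 88 | 82 |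
| beta | 5.00 | 89 | 89 |
| beta | 10.0 | 92 | 91 |
| beta | 20.0 | 85 | 83 |
| beta | 40.0 | 84 | 77 |

(standard deviation of a reading: 2 percentage points)

- for D the L are counted in
- in the second phase: Q; everything else is in the first
- charges count per volume of the first phase; a concentration in a rate is the amount of a species over the volume of its own phase; every rate counts per litre of the first phase
- as a solid, counted per litre of solution: L
- the numbers in the tables scatter with a standard deviation of 2 percentage points
- the earlier runs hold the two phases in the same ratio of volumes as the flask asked about

1. amount of D and L together at 1.0 h, in percent of the J charged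
2. concentration of D in solution at 1.0 h, in percent of saturation

**Frozen solution.** In both runs D ran close to L once crystals stood, so I froze dissolved D at saturation and drew the loss of D as a straight line, a pseudo-zero-order loss.

**Spare Q.** The beta run fell from 92% to 84% between 10.0 min and 40.0 min, but the theta run stayed flat within the scatter of 2 percentage points. I therefore counted Q only above theta's 2 equiv, and the flask held a third of beta's Q above that line. That gave 5.3 points per hour. I called this the spare-Q loss, the points of D and L lost per hour from a saturated solution, in proportion to Q above theta's charge. From theta's last 96% I reckoned 90.7% for the flask at 1.0 h, and I kept its dissolved D at 100 percent of saturation.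

**The forecast.** It gave 89% and 100% of saturation, reasoning “so the solution looks saturated once crystals are present”. My figure stood higher than the forecast's.

**The flask.** It gave 90.4% and 97.2% of saturation, so the forecast held.

    X ⇌ Q, rate k1*([X] - [Q]/K1) per volume of the first phase (partition coefficient = 0.700, kL = 5.70 min⁻¹)
    J + X → D (k = 1.50 M⁻¹ min⁻¹)
    X + D → G (k = 0.170 M⁻¹ min⁻¹)
    L ⇌ D, rate k4*(cs4 - [D]) while solid is left; crystals form when [D] > cs4 (solubility = 5.80 mM, k = 1.40 min⁻¹)
    X + Z → E (k = 0.200 M⁻¹ min⁻¹)

**What carried it.** The freezing step carried the weight: how little D dissolves is the main reason that this flask held 90.4% of D and L together at 1.0 h, since the same flask without that low solubility held 13.6%. In this flask, the spare-Q loss taken from 94.1% at 0.250 h gives 90.1% at 1.0 h. For the neighbour left until 4.0 h, the same loss from 90.4% gives 74.5%; that neighbour gave 77.2%.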